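**Plan**
Retrosynthetically, the two phenolic O–acyl bonds at C5 and C7 are cut first, then the C3–O3 bond together with the O4-to-O3 acyl shift, and last the three ester bonds back to (2S)-pinocembrin and hexanoic anhydride.
The enabling feature is the hexanoyloxy group on C3 directly beside the C4 ketone of the pyranone ring C: an α-acyloxy ketone can be derived from an epoxidised enol ester that already carries its acyl group on the C4 oxygen.
Forward, no ring is built: the flavanone skeleton (rings A, B and C) is bought, the phenols and then the C4 enol are acylated, the C3=C4 bond is epoxidised and rearranged, and the phenols are unmasked.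
C2 comes unchanged from (2S)-pinocembrin (its descriptor becomes R only because C3 gains oxygen); C3 is set by oxygen transfer anti to the C2 phenyl and kept through a retentive acyl shift.

Key step: step 3

Assumption: commercial natural (2S)-pinocembrin is taken as a single enantiomer; a scalemic batch would first be upgraded by preparative chromatography on a chiral phase, because no later step can correct C2.

Step 1
Reactants: 1 (2S)-pinocembrin; 2 hexanoic anhydride
Product: 3 (2S)-4-oxo-2-phenylchromane-5,7-diyl dihexanoate
Conditions: 2 (2.5 equiv), DMAP (0.1 equiv), pyridine, 0 °C to rt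
Reagents that add atoms: none
Why: DMAP-catalysed O-acylation (nucleophilic acyl transfer catalysis) should esterify both phenols, the chelated 5-OH included, while the weakly basic medium leaves the ketone and the C2 centre untouched and deactivates ring A for the later acid and oxidant.

Step 2
Reactants: 3 (2S)-4-oxo-2-phenylchromane-5,7-diyl dihexanoate; 2 hexanoic anhydride
Product: 4 (2S)-2-phenyl-2H-chromene-4,5,7-triyl trihexanoate
Conditions: 2 (5 equiv), HClO4 (70% aq., 0.02 equiv), CH2Cl2, 0 °C to rt; NaOAc quench
Reagents that add atoms: none
Why: Acid-catalysed enol acylation of a ketone with a carboxylic anhydride (perchloric acid/anhydride conditions) should give the C3=C4 enol hexanoate as the only regioisomer, since C3 is the sole enolisable position, and C2 is not involved as long as the pyran ring stays closed, which the low temperature and buffered quench are meant to ensure.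

Step 3
Reactants: 4 (2S)-2-phenyl-2H-chromene-4,5,7-triyl trihexanoate
Product: 6 (2R,3R)-4-oxo-2-phenylchromane-3,5,7-triyl trihexanoate, via acyloxy epoxide 5 (not isolated)
Conditions: DMDO (dried, ca. 0.07 M in acetone, 1.5 equiv), CH2Cl2, 0 °C to rt; evaporate; TsOH (anhydrous, 0.1 equiv), CH2Cl2, 0 °C
Reagents that add atoms: dimethyldioxirane, CC1(C)OO1
Why: Dimethyldioxirane should deliver one oxygen atom in a concerted fashion to the C3=C4 enol ester bond to give acyloxy epoxide 5; the sulfonic acid then protonates the oxirane oxygen, the C4–O bond ionises to a benzylic cation stabilised by the acyloxy oxygen and by O1 through ring A, and the freed C3 hydroxyl takes over the hexanoyl group through a five-membered cyclic hemi-orthoester while the C4 carbonyl forms. The closest known reaction type is the dioxirane epoxidation of enol esters followed by the strong-acid, retentive mode of the enol ester epoxide to α-acyloxy ketone rearrangement. No ring of the product is closed, the oxirane being transient. The new stereocentre C3 (R) is set under substrate control, the C2 phenyl group shielding one face of the adjacent alkene so that oxygen arrives anti to it, and because the C3–O bond made in the epoxidation is never broken the ester ends 2,3-trans. The step needs facial selectivity (C2 phenyl), chemoselectivity for the alkene over ring A (secured by the two electron-withdrawing aryl ester groups) and the retentive over the concerted invertive acyl shift (secured by anhydrous strong acid and the cation-stabilising O1). Exclusion of water should prevent loss of the acyl group as hexanoic acid, and any acyl exchange with the peri 5-ester is degenerate because all acyl groups are hexanoyl.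

Step 4
Reactants: 6 (2R,3R)-4-oxo-2-phenylchromane-3,5,7-triyl trihexanoate
Product: 7 (2R,3R)-5,7-dihydroxy-4-oxo-2-phenylchroman-3-yl hexanoate
Conditions: NH4OAc (10 equiv), MeOH–THF (4:1), rt
Reagents that add atoms: none
Why: Chemoselective, ammonium acetate-mediated methanolysis of aryl esters beside an alkyl ester should remove the 5- and 7-hexanoates, whose phenoxide leaving groups are conjugated to the C4 carbonyl, while the secondary C3 ester stays and the near-neutral medium spares C2 and C3.

**Compound list**
1 | (2S)-pinocembrin, (2S)-5,7-dihydroxy-2-phenylchroman-4-one | O=C1C[C@@H](c2ccccc2)Oc2cc(O)cc(O)c21 | starting material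
2 | hexanoic anhydride | CCCCCC(=O)OC(=O)CCCCC | starting material
3 | (2S)-4-oxo-2-phenylchromane-5,7-diyl dihexanoate | O=C1C[C@@H](c2ccccc2)Oc2cc(OC(=O)CCCCC)cc(OC(=O)CCCCC)c21 | intermediate
4 | (2S)-2-phenyl-2H-chromene-4,5,7-triyl trihexanoate | CCCCCC(=O)OC1=C[C@@H](c2ccccc2)Oc2cc(OC(=O)CCCCC)cc(OC(=O)CCCCC)c21 | intermediate
5 | (2R,3R,4R)-3,4-epoxy-2-phenylchromane-4,5,7-triyl trihexanoate | CCCCCC(=O)O[C@@]12O[C@@H]1[C@@H](c1ccccc1)Oc1cc(OC(=O)CCCCC)cc(OC(=O)CCCCC)c12 | intermediate
6 | (2R,3R)-4-oxo-2-phenylchromane-3,5,7-triyl trihexanoate | CCCCCC(=O)O[C@H]1C(=O)c2c(OC(=O)CCCCC)cc(OC(=O)CCCCC)cc2O[C@@H]1c1ccccc1 | intermediate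
7 | (2R,3R)-5,7-dihydroxy-4-oxo-2-phenylchroman-3-yl hexanoate | CCCCCC(=O)O[C@H]1C(=O)c2c(O)cc(O)cc2O[C@@H]1c1ccccc1 | target

Total step count: 4. Longest linear sequence: 4 steps, from 1 to 7.

**Steps most likely to fail**

Step 2. The strong acid may open the pyran ring by retro-oxa-Michael cleavage and so erode the C2 configuration, or the enol acylation beside the peri 5-ester may stall. The fallback leaves 3 and avoids protic acid. Soft enolisation with TMSOTf and Et3N in CH2Cl2 at 0 °C should give (2S)-2-phenyl-4-(trimethylsilyloxy)-2H-chromene-5,7-diyl dihexanoate F1. CuCl-promoted O-acylation of this silyl enol ether with hexanoyl chloride in 1,3-dimethyl-2-imidazolidinone would then exchange silicon for the hexanoyl group and return to 4.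

Step 3. Oxygen transfer may show poor facial discrimination, the labile epoxide may shift its acyloxy group in the concerted invertive sense towards the 2,3-cis ester, or adventitious water may strip the acyl group. The fallback leaves 4 and installs the C3 oxygen by dihydroxylation instead. OsO4 (catalytic) with N-methylmorpholine N-oxide in acetone–water should add anti to the C2 phenyl; the C4 hydroxy ester so formed collapses to the ketone with loss of hexanoic acid. This would give (2R,3R)-3-hydroxy-4-oxo-2-phenylchromane-5,7-diyl dihexanoate F2. Esterification of the free 3-hydroxyl with 2 and DMAP in pyridine then comes back to the route at 6.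

Step 4. The C3 ester, activated by the neighbouring ketone, may be partly cleaved along with the aryl esters, or the hindered 5-ester may resist solvolysis. The fallback leaves 1 and makes the phenol protection orthogonal to the ester.
- Benzyl chloroformate in pyridine should give (2S)-5,7-bis(benzyloxycarbonyloxy)-2-phenylchroman-4-one F3.
- Enol acylation with 2 and catalytic HClO4 would give (2S)-5,7-bis(benzyloxycarbonyloxy)-2-phenyl-2H-chromen-4-yl hexanoate F4.
- Dimethyldioxirane followed by TsOH should pass through (2R,3R,4R)-5,7-bis(benzyloxycarbonyloxy)-3,4-epoxy-2-phenylchroman-4-yl hexanoate F5 to (2R,3R)-5,7-bis(benzyloxycarbonyloxy)-4-oxo-2-phenylchroman-3-yl hexanoate F6.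
- Hydrogenolysis with H2 over Pd/C in ethyl acetate at rt would remove both carbonates under neutral conditions and arrive at 7.

**Further compounds**
F1 | step 2 | (2S)-2-phenyl-4-(trimethylsilyloxy)-2H-chromene-5,7-diyl dihexanoate | C[Si](C)(C)OC1=C[C@@H](c2ccccc2)Oc2cc(OC(=O)CCCCC)cc(OC(=O)CCCCC)c21
F2 | step 3 | (2R,3R)-3-hydroxy-4-oxo-2-phenylchromane-5,7-diyl dihexanoate | O[C@H]1C(=O)c2c(OC(=O)CCCCC)cc(OC(=O)CCCCC)cc2O[C@@H]1c1ccccc1
F3 | step 4 | (2S)-5,7-bis(benzyloxycarbonyloxy)-2-phenylchroman-4-one | O=C1C[C@@H](c2ccccc2)Oc2cc(OC(=O)OCc3ccccc3)cc(OC(=O)OCc3ccccc3)c21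
F4 | step 4 | (2S)-5,7-bis(benzyloxycarbonyloxy)-2-phenyl-2H-chromen-4-yl hexanoate | CCCCCC(=O)OC1=C[C@@H](c2ccccc2)Oc2cc(OC(=O)OCc3ccccc3)cc(OC(=O)OCc3ccccc3)c21
F5 | step 4 | (2R,3R,4R)-5,7-bis(benzyloxycarbonyloxy)-3,4-epoxy-2-phenylchroman-4-yl hexanoate | CCCCCC(=O)O[C@@]12O[C@@H]1[C@@H](c1ccccc1)Oc1cc(OC(=O)OCc3ccccc3)cc(OC(=O)OCc3ccccc3)c12
F6 | step 4 | (2R,3R)-5,7-bis(benzyloxycarbonyloxy)-4-oxo-2-phenylchroman-3-yl hexanoate | CCCCCC(=O)O[C@H]1C(=O)c2c(OC(=O)OCc3ccccc3)cc(OC(=O)OCc3ccccc3)cc2O[C@@H]1c1ccccc1
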